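## Retrosynthetic overview

1. Target ⇒ desilylation of the right-half 3-silyl ether ⇒ left-half C7 ketone: MeLi adds equatorially (axial tertiary oxygen) and one Ac2O quench installs all three acetates.
2. C7 ketone ⇒ central CH2–CH2 bond by radical conjugate addition of a right-half primary iodide to a left-half exocyclic enone.
3. Right-half iodide ⇐ bis-epoxy farnesyl acetate: one cascade closes oxepane ring D, then cyclohexane ring C; the acetate captures the cation (sets C7′) and iodide opens the resulting dioxanium ion.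
4. Left-half enone ⇐ bis-epoxy vinyl ketone (from geranylacetone): one cascade closes oxepane ring A, then cyclohexanone ring B, terminated by a sulfonium silyl enol ether.
5. All epoxide stereocentres come from ketone-catalysed (dioxirane) asymmetric epoxidation of the two achiral polyenes; the two halves are built in separate flasks and then joined.

Reading of the target: both halves are trans-fused (3S,5aS,6S,9aS) perhydro-1-benzoxepines; they differ at C7 (left 7R, acetate axial and cis to the 5a-methyl; right 7S, acetate equatorial) and at O3 (left acetate, right free OH).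

Assumption: each bicycle is numbered as a 1-benzoxepine (O1, C2–C5, C5a, C6–C9, C9a), the left half is the one with the secondary acetate, primed locants belong to the right half, and (2E,6E)-farnesyl acetate and (E)-geranylacetone are bought as single geometric isomers.

## Route

Step 1
Reactants: 1 (2E,6E)-farnesyl acetate
Product: 3 (2E,6S,7S,10S)-6,7:10,11-diepoxy-3,7,11-trimethyldodec-2-en-1-yl acetate, via 10,11-monoepoxide 2 (not isolated)
Conditions: L-fructose-derived enantiomer of the Shi ketone (0.6 equiv), KHSO5 (as 2KHSO5·KHSO4·K2SO4), K2CO3, Bu4NHSO4, MeCN/CH2(OMe)2/aq. Na2B4O7 buffer (pH 10.5), 0 °C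
Reagents that add atoms: potassium peroxymonosulfate KHSO5, [K+].[O-]S(=O)(=O)OO
Why: Shi asymmetric epoxidation: the chiral dioxirane epoxidises the two electron-rich trisubstituted alkenes through a spiro transition state (6S,7S and 10S with this catalyst enantiomer), while the 2,3-alkene is deactivated by the allylic acetate and stays intact.

Step 2
Reactants: 3 (2E,6S,7S,10S)-6,7:10,11-diepoxy-3,7,11-trimethyldodec-2-en-1-yl acetate
Product: 5 (3S,5aS,6S,7S,9aS)-3-[tert-butyl(dimethyl)silyl]oxy-6-(iodomethyl)-2,2,5a,7-tetramethyldecahydro-1-benzoxepin-7-yl acetate, via dioxanium triflate 4 (not isolated)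
Conditions: TBSOTf (1.1 equiv), 2,6-di-tert-butyl-4-methylpyridine, CH2Cl2 (0.01 M), −78 °C, 1 h; then Bu4NI (3 equiv), −78 → 0 °C
Reagents that add atoms: tert-butyldimethylsilyl triflate, CC(C)(C)[Si](C)(C)OS(=O)(=O)C(F)(F)F; tetrabutylammonium iodide, CCCC[N+](CCCC)(CCCC)CCCC.[I-]
Why: Proposed new method: the silyl triflate activates the terminal epoxide, the 6,7-epoxide oxygen opens it at C11 to a bicyclic epoxonium ion (ring D, C3′ retained), the E-2,3-alkene opens that ion at C7 with inversion through a chair (ring C; C5a′, C9a′ and the equatorial C6′ side chain follow from the epoxide and alkene geometry), the tertiary cation is captured from the equatorial side by the acetate carbonyl as a trans-fused 1,3-dioxan-2-ylium ion (sets C7′, oxygen anti to the new C–C bond), and iodide opens this ion by SN2 at the primary CH2–O carbon so that the acetyl group ends on the tertiary oxygen; the closest known reactions are silyl-triflate-promoted tandem oxa/carbacyclisation of polyepoxy alkenes, acetate-assisted cation capture in acid cyclisations of farnesyl acetate, and halide opening of 1,3-dioxan-2-ylium ions at the primary carbon (Hanessian–Hullar type).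

Step 3
Reactants: 6 (5E)-6,10-dimethylundeca-5,9-dien-2-one [(E)-geranylacetone]
Product: 8 (5S,6S,9S)-5,6:9,10-diepoxy-6,10-dimethylundecan-2-one, via 9,10-monoepoxide 7 (not isolated)
Conditions: L-fructose-derived enantiomer of the Shi ketone (0.6 equiv), KHSO5 (as 2KHSO5·KHSO4·K2SO4), K2CO3, Bu4NHSO4, MeCN/CH2(OMe)2/aq. Na2B4O7 buffer (pH 10.5), 0 °C
Reagents that add atoms: potassium peroxymonosulfate KHSO5, [K+].[O-]S(=O)(=O)OO
Why: Shi asymmetric epoxidation: both trisubstituted alkenes are epoxidised in the same facial sense (5S,6S and 9S), and the unactivated methyl ketone of the substrate is far too slow a dioxirane precursor to erode selectivity.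

Step 4
Reactants: 8 (5S,6S,9S)-5,6:9,10-diepoxy-6,10-dimethylundecan-2-one
Product: 12 (6S,7S,10S)-6,7:10,11-diepoxy-7,11-dimethyldodec-1-en-3-one, via lithium enolate 9 (not isolated), via Mannich base 10 (not isolated), via ammonium iodide 11 (not isolated)
Conditions: LiN(iPr)2, THF, −78 °C; Me2N=CH2 I (Eschenmoser's salt), −78 → 0 °C; crude amine, MeI, Et2O, rt; then aq. NaHCO3/CH2Cl2, rt
Reagents that add atoms: N,N-dimethylmethylideneammonium iodide, C=[N+](C)C.[I-]
Why: Kinetic deprotonation takes the methyl side of the ketone, the enolate is trapped in a Mannich reaction, and exhaustive methylation followed by E1cB (Hofmann-type) elimination unmasks the vinyl ketone without touching any stereocentre.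

Step 5
Reactants: 12 (6S,7S,10S)-6,7:10,11-diepoxy-7,11-dimethyldodec-1-en-3-one
Product: 16 (3S,5aS,9aS)-3-hydroxy-2,2,5a-trimethyl-6-methylideneoctahydro-1-benzoxepin-7(2H)-one, via sulfonium silyl enol ether 13 (not isolated), via sulfonium ketone 14 (not isolated), via silyl ether enone 15 (not isolated)
Conditions: Me2S (1.05 equiv), TMSOTf (1.1 equiv), 2,6-di-tert-butyl-4-methylpyridine, CH2Cl2, −78 °C, 20 min; then TMSOTf (1.1 equiv), −78 °C, 1 h; then DBU, −78 → 0 °C; 1 M aq. HCl/THF, 0 °C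
Reagents that add atoms: none
Why: Proposed new method: Me2S and TMSOTf (as Me2S–SiMe3 triflate) add 1,4 to the vinyl ketone to give a β-sulfonio silyl enol ether with the enol fixed at C2=C3, a second equivalent of TMSOTf then starts the same epoxide cascade (ring A by oxygen attack at C11, C3 retained) and the enol-ether carbon opens the epoxonium ion at the tertiary carbon with inversion through a chair (ring B; C5a and C9a from the 6S,7S-epoxide), after which DBU expels Me2S by E1cB to give the exocyclic enone and acid removes the silyl ether; the closest known reactions are sulfide/silyl-triflate Morita–Baylis–Hillman-type additions of enones to acetals and enol-silane-terminated oxa/carbacyclisation of diepoxides.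

Step 6
Reactants: 5 (3S,5aS,6S,7S,9aS)-3-[tert-butyl(dimethyl)silyl]oxy-6-(iodomethyl)-2,2,5a,7-tetramethyldecahydro-1-benzoxepin-7-yl acetate; 16 (3S,5aS,9aS)-3-hydroxy-2,2,5a-trimethyl-6-methylideneoctahydro-1-benzoxepin-7(2H)-one (1.3 equiv)
Product: 17 (3S,5aS,6S,7S,9aS)-3-[tert-butyl(dimethyl)silyl]oxy-6-{2-[(3S,5aS,6S,9aS)-3-hydroxy-2,2,5a-trimethyl-7-oxodecahydro-1-benzoxepin-6-yl]ethyl}-2,2,5a,7-tetramethyldecahydro-1-benzoxepin-7-yl acetate
Conditions: (Me3Si)3SiH (1.5 equiv, syringe pump), Et3B (0.3 equiv)/air, toluene, 0 °C → rt; then DBU (0.2 equiv), rt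
Reagents that add atoms: none
Why: Giese radical conjugate addition: iodine abstraction from 5 gives a primary radical that adds to the unhindered CH2 terminus of the enone, hydrogen transfer to the α-keto radical occurs anti to the axial 5a-methyl, and DBU equilibration secures the equatorial C6 side chain (6S).

Step 7
Reactants: 17 (3S,5aS,6S,7S,9aS)-3-[tert-butyl(dimethyl)silyl]oxy-6-{2-[(3S,5aS,6S,9aS)-3-hydroxy-2,2,5a-trimethyl-7-oxodecahydro-1-benzoxepin-6-yl]ethyl}-2,2,5a,7-tetramethyldecahydro-1-benzoxepin-7-yl acetate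
Product: 19 (3S,5aS,6S,7R,9aS)-7-acetoxy-6-{2-[(3S,5aS,6S,7S,9aS)-7-acetoxy-3-[tert-butyl(dimethyl)silyl]oxy-2,2,5a,7-tetramethyldecahydro-1-benzoxepin-6-yl]ethyl}-2,2,5a,7-tetramethyldecahydro-1-benzoxepin-3-yl acetate, via trilithium trialkoxide 18 (not isolated)
Conditions: MeLi (6 equiv), THF/Et2O, −78 → 0 °C; then Ac2O (12 equiv), DMAP, 0 °C → rt
Reagents that add atoms: methyllithium, [Li]C; acetic anhydride, CC(=O)OC(C)=O
Why: 1,2-Addition of MeLi to the cyclohexanone occurs from the equatorial side because the axial face is blocked by the 1,3-diaxial 5a-methyl, giving the axial tertiary alkoxide (7R); excess MeLi also deprotonates the C3 hydroxyl and cleaves the tertiary acetate, and the three lithium alkoxides are acetylated in the same flask (alkoxide acylation).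

Step 8
Reactants: 19 (3S,5aS,6S,7R,9aS)-7-acetoxy-6-{2-[(3S,5aS,6S,7S,9aS)-7-acetoxy-3-[tert-butyl(dimethyl)silyl]oxy-2,2,5a,7-tetramethyldecahydro-1-benzoxepin-6-yl]ethyl}-2,2,5a,7-tetramethyldecahydro-1-benzoxepin-3-yl acetate
Product: 20 CNP0169816.1: (3S,5aS,6S,7R,9aS)-7-acetoxy-6-{2-[(3S,5aS,6S,7S,9aS)-7-acetoxy-3-hydroxy-2,2,5a,7-tetramethyldecahydro-1-benzoxepin-6-yl]ethyl}-2,2,5a,7-tetramethyldecahydro-1-benzoxepin-3-yl acetate
Conditions: HF·pyridine, pyridine/THF, 0 °C → rt
Reagents that add atoms: none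
Why: Fluoride-mediated desilylation cleaves only the Si–O bond, so the three acetates and all ten stereocentres are untouched.

## Compound list

1 | (2E,6E)-farnesyl acetate [(2E,6E)-3,7,11-trimethyldodeca-2,6,10-trien-1-yl acetate] | CC(=O)OC/C=C(\C)CC/C=C(\C)CCC=C(C)C | starting material
2 | (2E,6E,10S)-10,11-epoxy-3,7,11-trimethyldodeca-2,6-dien-1-yl acetate | CC(=O)OC/C=C(\C)CC/C=C(\C)CC[C@@H]1OC1(C)C | intermediate
3 | (2E,6S,7S,10S)-6,7:10,11-diepoxy-3,7,11-trimethyldodec-2-en-1-yl acetate | CC(=O)OC/C=C(\C)CC[C@@H]1O[C@@]1(C)CC[C@@H]1OC1(C)C | intermediate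
4 | right-half tricyclic 2-methyl-1,3-dioxan-2-ylium triflate (dioxanium ring trans-fused across C6′–CH2–O and C7′–O, C7′–O equatorial, 3′-OTBS) | O1C[C@H]2[C@]3(C)CC[C@H](O[Si](C)(C)C(C)(C)C)C(C)(C)O[C@H]3CC[C@]2(C)[O+]=C1C.[O-]S(=O)(=O)C(F)(F)F | intermediate
5 | (3S,5aS,6S,7S,9aS)-3-[tert-butyl(dimethyl)silyl]oxy-6-(iodomethyl)-2,2,5a,7-tetramethyldecahydro-1-benzoxepin-7-yl acetate | IC[C@H]1[C@]2(C)CC[C@H](O[Si](C)(C)C(C)(C)C)C(C)(C)O[C@H]2CC[C@]1(C)OC(C)=O | intermediate
6 | (5E)-6,10-dimethylundeca-5,9-dien-2-one [(E)-geranylacetone] | CC(=O)CC/C=C(\C)CCC=C(C)C | starting material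
7 | (5E,9S)-9,10-epoxy-6,10-dimethylundec-5-en-2-one | CC(=O)CC/C=C(\C)CC[C@@H]1OC1(C)C | intermediate
8 | (5S,6S,9S)-5,6:9,10-diepoxy-6,10-dimethylundecan-2-one | CC(=O)CC[C@@H]1O[C@@]1(C)CC[C@@H]1OC1(C)C | intermediate
9 | lithium (5S,6S,9S)-5,6:9,10-diepoxy-6,10-dimethylundec-1-en-2-olate | [Li]OC(=C)CC[C@@H]1O[C@@]1(C)CC[C@@H]1OC1(C)C | intermediate
10 | (6S,7S,10S)-1-(dimethylamino)-6,7:10,11-diepoxy-7,11-dimethyldodecan-3-one | CN(C)CCC(=O)CC[C@@H]1O[C@@]1(C)CC[C@@H]1OC1(C)C | intermediate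
11 | (6S,7S,10S)-6,7:10,11-diepoxy-N,N,N,7,11-pentamethyl-3-oxododecan-1-aminium iodide | C[N+](C)(C)CCC(=O)CC[C@@H]1O[C@@]1(C)CC[C@@H]1OC1(C)C.[I-] | intermediate
12 | (6S,7S,10S)-6,7:10,11-diepoxy-7,11-dimethyldodec-1-en-3-one | C=CC(=O)CC[C@@H]1O[C@@]1(C)CC[C@@H]1OC1(C)C | intermediate
13 | dimethyl[(2Z,6S,7S,10S)-6,7:10,11-diepoxy-7,11-dimethyl-3-(trimethylsilyloxy)dodec-2-en-1-yl]sulfonium triflate | C[S+](C)C/C=C(\O[Si](C)(C)C)CC[C@@H]1O[C@@]1(C)CC[C@@H]1OC1(C)C.[O-]S(=O)(=O)C(F)(F)F | intermediate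
14 | dimethyl{[(3S,5aS,6S,9aS)-2,2,5a-trimethyl-7-oxo-3-(trimethylsilyloxy)decahydro-1-benzoxepin-6-yl]methyl}sulfonium triflate | C[Si](C)(C)O[C@H]1CC[C@]2(C)[C@H](CCC(=O)[C@H]2C[S+](C)C)OC1(C)C.[O-]S(=O)(=O)C(F)(F)F | intermediate
15 | (3S,5aS,9aS)-2,2,5a-trimethyl-6-methylidene-3-(trimethylsilyloxy)octahydro-1-benzoxepin-7(2H)-one | C[Si](C)(C)O[C@H]1CC[C@]2(C)[C@H](CCC(=O)C2=C)OC1(C)C | intermediate
16 | (3S,5aS,9aS)-3-hydroxy-2,2,5a-trimethyl-6-methylideneoctahydro-1-benzoxepin-7(2H)-one | O[C@H]1CC[C@]2(C)[C@H](CCC(=O)C2=C)OC1(C)C | intermediate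
17 | (3S,5aS,6S,7S,9aS)-3-[tert-butyl(dimethyl)silyl]oxy-6-{2-[(3S,5aS,6S,9aS)-3-hydroxy-2,2,5a-trimethyl-7-oxodecahydro-1-benzoxepin-6-yl]ethyl}-2,2,5a,7-tetramethyldecahydro-1-benzoxepin-7-yl acetate | O[C@H]1CC[C@]2(C)[C@H](CCC(=O)[C@H]2CC[C@H]2[C@]3(C)CC[C@H](O[Si](C)(C)C(C)(C)C)C(C)(C)O[C@H]3CC[C@]2(C)OC(C)=O)OC1(C)C | intermediate
18 | trilithium 3,7,7′-trialkoxide of the coupled skeleton (left 7R with equatorial methyl, 3′-OTBS) | [Li]O[C@H]1CC[C@]2(C)[C@H](CC[C@@](C)(O[Li])[C@H]2CC[C@H]2[C@]3(C)CC[C@H](O[Si](C)(C)C(C)(C)C)C(C)(C)O[C@H]3CC[C@]2(C)O[Li])OC1(C)C | intermediate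
19 | (3S,5aS,6S,7R,9aS)-7-acetoxy-6-{2-[(3S,5aS,6S,7S,9aS)-7-acetoxy-3-[tert-butyl(dimethyl)silyl]oxy-2,2,5a,7-tetramethyldecahydro-1-benzoxepin-6-yl]ethyl}-2,2,5a,7-tetramethyldecahydro-1-benzoxepin-3-yl acetate | CC(=O)O[C@H]1CC[C@]2(C)[C@H](CC[C@@](C)(OC(C)=O)[C@H]2CC[C@H]2[C@]3(C)CC[C@H](O[Si](C)(C)C(C)(C)C)C(C)(C)O[C@H]3CC[C@]2(C)OC(C)=O)OC1(C)C | intermediate
20 | CNP0169816.1: (3S,5aS,6S,7R,9aS)-7-acetoxy-6-{2-[(3S,5aS,6S,7S,9aS)-7-acetoxy-3-hydroxy-2,2,5a,7-tetramethyldecahydro-1-benzoxepin-6-yl]ethyl}-2,2,5a,7-tetramethyldecahydro-1-benzoxepin-3-yl acetate | CC(=O)O[C@H]1CC[C@]2(C)[C@H](CC[C@@](C)(OC(C)=O)[C@H]2CC[C@H]2[C@]3(C)CC[C@H](O)C(C)(C)O[C@H]3CC[C@]2(C)OC(C)=O)OC1(C)C | target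

## Step count and risk

Total: 8 steps. Longest linear sequence: 6 steps (3, 4, 5, 6, 7, 8 from geranylacetone); the farnesyl acetate branch adds steps 1 and 2.

Three steps most likely to fail:

Step 2 (proposed new cascade). The tertiary cation may lose a proton to alkenes instead of being held by the acetate, and iodide attack at the β-branched CH2 may be slow. Fallback with known chemistry, setting out from 3 and coming back at 5: run the silyl-triflate cascade without iodide so that it ends by proton loss (TBSOTf, 2,6-di-tert-butyl-4-methylpyridine, CH2Cl2, −78 °C), which gives the exocyclic alkene acetate F1 together with its 7,8-alkene isomer F2. Epoxidise both from the face away from the 5a-methyl (mCPBA, NaHCO3, CH2Cl2, 0 °C) to the spiro-epoxide F3 and the 7,8-epoxide F4. Reduce the mixture with LiAlH4 (THF, 0 °C → rt), which opens each epoxide at its less substituted carbon and removes the acetate, so both converge on the diol F5 (equatorial tertiary OH, axial methyl). Convert the primary alcohol to the hydroxy iodide F6 (I2, PPh3, imidazole, CH2Cl2) and acetylate the tertiary alcohol (Ac2O, DMAP, Et3N, 40 °C) to reach 5.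

Step 5 (proposed new cascade). Free Me2S may open a silyl-activated epoxide, or the epoxide cascade may start before the enol ether has formed. Fallback with known chemistry, setting out from 12 and coming back at 15: add PhSSiMe3 1,4 to the vinyl ketone (cat. Bu4NF, THF, −40 °C) to isolate the neutral thio silyl enol ether F7. Subject it to the established enol-silane-terminated cascade (cat. TMSOTf, 2,6-di-tert-butyl-4-methylpyridine, CH2Cl2, −78 °C), in which the silyl group moves from the enol oxygen to O3, giving the phenylthio ketone F8. Oxidise at sulfur (mCPBA, 1.0 equiv, −78 °C) to the sulfoxide F9 and warm (toluene, 60 °C) for syn-elimination to the silyl ether enone 15, which the acid work-up of step 5 converts to 16.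

Step 7 (methyl addition with triple acetylation). MeLi may enolise the hindered ketone, and the axial tertiary alkoxide may acetylate incompletely. Fallback setting out from 17 and coming back at 19: treat 17 with dimethylsulfoxonium methylide (Me3S(O)I, NaH, DMSO, rt), which adds reversibly and closes from the equatorial side to the spiro-epoxide F10 (CH2 equatorial, O axial). Open it at CH2 with LiBHEt3 (THF, 0 °C), which also removes the tertiary acetate, to give the triol F11. Form the three alkoxides with KN(SiMe3)2 and acetylate with Ac2O (THF, −78 °C → rt) to reach 19.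

Further compounds

F1 | step 2 | exocyclic alkene acetate: 7′-methylidene right-half bicycle with equatorial 6′-CH2OAc and 3′-OTBS | CC(=O)OC[C@H]1[C@]2(C)CC[C@H](O[Si](C)(C)C(C)(C)C)C(C)(C)O[C@H]2CCC1=C
F2 | step 2 | 7,8-alkene isomer of F1 (7′-methyl, C7′=C8′) | CC(=O)OC[C@H]1[C@]2(C)CC[C@H](O[Si](C)(C)C(C)(C)C)C(C)(C)O[C@H]2CC=C1C
F3 | step 2 | spiro-epoxide of F1 (O equatorial, trans to the 5a′-methyl) | CC(=O)OC[C@H]1[C@]2(C)CC[C@H](O[Si](C)(C)C(C)(C)C)C(C)(C)O[C@H]2CC[C@@]13CO3
F4 | step 2 | 7,8-epoxide of F2 (O trans to the 5a′-methyl) | CC(=O)OC[C@H]1[C@]2(C)CC[C@H](O[Si](C)(C)C(C)(C)C)C(C)(C)O[C@H]2C[C@@H]3O[C@]13C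
F5 | step 2 | diol: 5 with CH2OH in place of CH2I and free 7′-OH | OC[C@H]1[C@]2(C)CC[C@H](O[Si](C)(C)C(C)(C)C)C(C)(C)O[C@H]2CC[C@]1(C)O
F6 | step 2 | hydroxy iodide: 5 with free 7′-OH | IC[C@H]1[C@]2(C)CC[C@H](O[Si](C)(C)C(C)(C)C)C(C)(C)O[C@H]2CC[C@]1(C)O
F7 | step 5 | (2Z,6S,7S,10S)-6,7:10,11-diepoxy-7,11-dimethyl-1-(phenylsulfanyl)-3-(trimethylsilyloxy)dodec-2-ene | C[Si](C)(C)O/C(=C\CSc1ccccc1)CC[C@@H]1O[C@@]1(C)CC[C@@H]1OC1(C)C
F8 | step 5 | (3S,5aS,6S,9aS)-2,2,5a-trimethyl-6-[(phenylsulfanyl)methyl]-3-(trimethylsilyloxy)octahydro-1-benzoxepin-7(2H)-one | C[Si](C)(C)O[C@H]1CC[C@]2(C)[C@H](CCC(=O)[C@H]2CSc2ccccc2)OC1(C)C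
F9 | step 5 | sulfoxide of F8 (both configurations at sulfur) | C[Si](C)(C)O[C@H]1CC[C@]2(C)[C@H](CCC(=O)[C@H]2CS(=O)c2ccccc2)OC1(C)C
F10 | step 7 | spiro-epoxide of 17 at C7 (CH2 equatorial, O axial and cis to the 5a-methyl) | O[C@H]1CC[C@]2(C)[C@H](CC[C@]3(CO3)[C@H]2CC[C@H]2[C@]3(C)CC[C@H](O[Si](C)(C)C(C)(C)C)C(C)(C)O[C@H]3CC[C@]2(C)OC(C)=O)OC1(C)C
F11 | step 7 | 3,7,7′-triol: 19 with the three acetyl groups replaced by H | O[C@H]1CC[C@]2(C)[C@H](CC[C@@](C)(O)[C@H]2CC[C@H]2[C@]3(C)CC[C@H](O[Si](C)(C)C(C)(C)C)C(C)(C)O[C@H]3CC[C@]2(C)O)OC1(C)C
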